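**Retrosynthetic overview**
- The target comes from global acid deprotection of a tert-butyl ester/ketal precursor; its CH2CHO arm comes from aldehyde-selective Wacker oxidation of a vinyl group.
- Key disconnection: the enol-ether C–O bond of the formyl-alkylidene dihydrofuran, closed late by 5-exo-dig attack of a tertiary hydroxyl on an alkyne with in-flask capture of a formyl equivalent. This is the only ring and it is formed last.
- The (Z)-enynol comes from a Sonogashira coupling of a terminal alkyne with a (Z)-iodo tertiary alcohol.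
- Both stereocentres come from one enantioselective boron Ireland–Claisen rearrangement of an (E)-pentenynyl ester.
- The ester comes from a 3-methylidene acid (diketene plus a ketal Grignard reagent) and (E)-pent-2-en-4-yn-1-ol.

Assumption: the (R,R)-diazaborolidine controller is taken to induce the mirror image of the facial sense in the (S,S) form's reported α-isopropenyl ester rearrangements (recalled, not checked); if the sense is opposite, its enantiomer is used and nothing else changes.

**Step 1**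
Reactants: 1 2-(3-chloropropyl)-2-methyl-1,3-dioxolane; 2 diketene (4-methylideneoxetan-2-one)
Product: 4 3-methylidene-6-(2-methyl-1,3-dioxolan-2-yl)hexanoic acid, via Grignard reagent 3 (not isolated)
Conditions: 1, Mg, THF, reflux; then added to 2, NiCl2 (5 mol%), THF, −30 → 0 °C; aq. NH4Cl, citric acid to pH 3
Reagents that add atoms: none
Why: Ni-catalysed Kumada-type cross-coupling of the Grignard reagent at the vinylic C–O bond of diketene opens the enol lactone to the 3-methylidene carboxylate, with the ketal protecting the ketone; no stereocentre is formed.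

**Step 2**
Reactants: 4 3-methylidene-6-(2-methyl-1,3-dioxolan-2-yl)hexanoic acid; 5 (2E)-pent-2-en-4-yn-1-ol
Product: 6 (2E)-pent-2-en-4-yn-1-yl 3-methylidene-6-(2-methyl-1,3-dioxolan-2-yl)hexanoate
Conditions: DCC, DMAP (5 mol%), CH2Cl2, 0 °C
Reagents that add atoms: none
Why: Steglich esterification at 0 °C with little DMAP acylates the primary allylic alcohol without moving the β,γ-double bond into conjugation.

**Step 3**
Reactants: 6 (2E)-pent-2-en-4-yn-1-yl 3-methylidene-6-(2-methyl-1,3-dioxolan-2-yl)hexanoate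
Product: 9 (2R,3S)-3-ethynyl-2-[5-(2-methyl-1,3-dioxolan-2-yl)pent-1-en-2-yl]pent-4-enoic acid, via boron ketene acetal 7 (not isolated), via acyloxyborane 8 (not isolated)
Conditions: preformed (4R,5R)-2-bromo-4,5-diphenyl-1,3-bis{[3,5-bis(trifluoromethyl)phenyl]sulfonyl}-1,3,2-diazaborolidine (1.1 equiv), Et3N, toluene/hexane 2:1, −78 °C; then −20 → 4 °C, 48 h; aqueous work-up
Reagents that add atoms: none
Why: Corey's chiral-boron Ireland–Claisen rearrangement: soft enolisation gives the E(O) boron ketene acetal (alkenyl cis to the allylic oxygen), which rearranges through a chair transition state with the E-enyne substituent equatorial, so the two new centres form anti, and the (R,R)-sulfonamide framework selects the face that gives (2R,3S).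

**Step 4**
Reactants: 9 (2R,3S)-3-ethynyl-2-[5-(2-methyl-1,3-dioxolan-2-yl)pent-1-en-2-yl]pent-4-enoic acid
Product: 10 tert-butyl (2R,3S)-3-ethynyl-2-[5-(2-methyl-1,3-dioxolan-2-yl)pent-1-en-2-yl]pent-4-enoate
Conditions: tert-butyl 2,2,2-trichloroacetimidate (2 equiv), cyclohexane/CH2Cl2, rt
Reagents that add atoms: tert-butyl 2,2,2-trichloroacetimidate, CC(C)(C)OC(=N)C(Cl)(Cl)Cl
Why: acid-promoted O-alkylation by the imidate (tert-butyl ester formation) needs no base, so the epimerisable α-centre is untouched, and the ester stops the carboxyl group from adding to the alkyne in steps 6 and 7.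

**Step 5**
Reactants: 11 ethyl (2Z)-3-iodoprop-2-enoate
Product: 12 (3Z)-4-iodo-2-methylbut-3-en-2-ol
Conditions: MeMgBr (2.2 equiv), Et2O/THF, −78 → 0 °C; aq. NH4Cl
Reagents that add atoms: methylmagnesium bromide, C[Mg]Br
Why: double Grignard addition to the ester gives the tertiary alcohol with the Z-iodoalkene geometry retained.

**Step 6**
Reactants: 10 tert-butyl (2R,3S)-3-ethynyl-2-[5-(2-methyl-1,3-dioxolan-2-yl)pent-1-en-2-yl]pent-4-enoate; 12 (3Z)-4-iodo-2-methylbut-3-en-2-ol
Product: 13 tert-butyl (2R,3S,6Z)-3-ethenyl-8-hydroxy-8-methyl-2-[5-(2-methyl-1,3-dioxolan-2-yl)pent-1-en-2-yl]non-6-en-4-ynoate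
Conditions: PdCl2(PPh3)2 (3 mol%), CuI (5 mol%), Et3N, THF, rt
Reagents that add atoms: none
Why: Sonogashira coupling joins the terminal alkyne to the vinyl iodide with retention of the Z geometry that places the hydroxyl within reach of the alkyne; both stereocentres are untouched.

**Step 7**
Reactants: 13 tert-butyl (2R,3S,6Z)-3-ethenyl-8-hydroxy-8-methyl-2-[5-(2-methyl-1,3-dioxolan-2-yl)pent-1-en-2-yl]non-6-en-4-ynoate
Product: 16 tert-butyl (2R,3S)-3-[(1E)-1-(5,5-dimethylfuran-2(5H)-ylidene)-2-oxoethyl]-2-[5-(2-methyl-1,3-dioxolan-2-yl)pent-1-en-2-yl]pent-4-enoate, via dienol ether 14 (not isolated), via dioxolanyl acetal 15 (not isolated)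
Conditions: AgOTf (5 mol%), CH2Cl2, 0 °C → rt; then 2-methoxy-1,3-dioxolane (2 equiv), TMSOTf (5 mol%), −40 → −20 °C; then 5% aq. oxalic acid, THF, 0 °C
Reagents that add atoms: 2-methoxy-1,3-dioxolane, COC1OCCO1; water, O
Why: Proposed new method: the π-acid activates the alkyne for 5-exo-dig anti attack of the tertiary hydroxyl (the key ring C–O bond), and the vinyl-metal species, or the 2-alkylidene-2,5-dihydrofuran formed from it by protodemetalation, is captured at the exocyclic carbon by the 1,3-dioxolan-2-ylium ion (a formyl cation equivalent made from the orthoformate by TMSOTf), with loss of M+/H+ restoring the enol ether; mild acid then hydrolyses the vinylogous acetal to the push–pull enal, whose E geometry (CHO trans to the ring oxygen, the bulky sp3 substituent beside O) is both the retentive and the expected thermodynamic outcome; the closest known reaction types are the Ag- or Au-catalysed cycloisomerisation of (Z)-2-en-4-yn-1-ols to 2-alkylidene-2,5-dihydrofurans, Pt/Au carboalkoxylation with 1,3-shift of α-alkoxyalkyl cations, and the Lewis-acid addition of orthoformates to enol ethers.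

**Step 8**
Reactants: 16 tert-butyl (2R,3S)-3-[(1E)-1-(5,5-dimethylfuran-2(5H)-ylidene)-2-oxoethyl]-2-[5-(2-methyl-1,3-dioxolan-2-yl)pent-1-en-2-yl]pent-4-enoate
Product: 17 tert-butyl (2R,3S)-3-[(1E)-1-(5,5-dimethylfuran-2(5H)-ylidene)-2-oxoethyl]-2-[5-(2-methyl-1,3-dioxolan-2-yl)pent-1-en-2-yl]-5-oxopentanoate
Conditions: PdCl2(PhCN)2 (10 mol%), CuCl2·2H2O (10 mol%), AgNO2 (5 mol%), t-BuOH/MeNO2 15:1, O2 (1 atm), rt
Reagents that add atoms: dioxygen, O=O
Why: aldehyde-selective (anti-Markovnikov) nitrite-modified Wacker oxidation acts only on the monosubstituted vinyl group, whose branched allylic carbon and homoallylic ester favour oxygen at the terminus; the 1,1-disubstituted alkene and the push–pull diene are inert and no stereocentre is touched.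

**Step 9**
Reactants: 17 tert-butyl (2R,3S)-3-[(1E)-1-(5,5-dimethylfuran-2(5H)-ylidene)-2-oxoethyl]-2-[5-(2-methyl-1,3-dioxolan-2-yl)pent-1-en-2-yl]-5-oxopentanoate
Product: 18 (2R,3S)-3-[(1E)-1-(5,5-dimethylfuran-2(5H)-ylidene)-2-oxoethyl]-5-oxo-2-(6-oxohept-1-en-2-yl)pentanoic acid (CNP0150297.1)
Conditions: TFA/CH2Cl2 1:3, 0 °C; then H2O/THF, rt
Reagents that add atoms: water, O
Why: acidolysis of the tert-butyl ester and hydrolysis of the dioxolane (protecting-group removal) free the acid and the methyl ketone without base, so neither stereocentre nor the push–pull enal is disturbed.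

**Compound list**
1 | 2-(3-chloropropyl)-2-methyl-1,3-dioxolane | CC1(CCCCl)OCCO1 | starting material
2 | diketene (4-methylideneoxetan-2-one) | C=C1CC(=O)O1 | starting material
3 | [3-(2-methyl-1,3-dioxolan-2-yl)propyl]magnesium chloride | CC1(CCC[Mg]Cl)OCCO1 | intermediate (not isolated)
4 | 3-methylidene-6-(2-methyl-1,3-dioxolan-2-yl)hexanoic acid | C=C(CCCC1(C)OCCO1)CC(=O)O | intermediate
5 | (2E)-pent-2-en-4-yn-1-ol | OC/C=C/C#C | starting material
6 | (2E)-pent-2-en-4-yn-1-yl 3-methylidene-6-(2-methyl-1,3-dioxolan-2-yl)hexanoate | C=C(CCCC1(C)OCCO1)CC(=O)OC/C=C/C#C | intermediate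
7 | E(O) boron ketene acetal of 6, enolate oxygen bound to the (4R,5R)-4,5-diphenyl-1,3-bis{[3,5-bis(trifluoromethyl)phenyl]sulfonyl}-1,3,2-diazaborolidin-2-yl group, alkenyl cis to the pentenynyloxy group | C=C(CCCC1(C)OCCO1)/C=C(\OC/C=C/C#C)OB1N(S(=O)(=O)c2cc(C(F)(F)F)cc(C(F)(F)F)c2)[C@H](c2ccccc2)[C@@H](c2ccccc2)N1S(=O)(=O)c1cc(C(F)(F)F)cc(C(F)(F)F)c1 | intermediate (not isolated)
8 | acyloxyborane of acid 9 with the same (4R,5R)-diazaborolidine (B–O–C=O), (2R,3S) | C=C(CCCC1(C)OCCO1)[C@H](C(=O)OB1N(S(=O)(=O)c2cc(C(F)(F)F)cc(C(F)(F)F)c2)[C@H](c2ccccc2)[C@@H](c2ccccc2)N1S(=O)(=O)c1cc(C(F)(F)F)cc(C(F)(F)F)c1)[C@H](C=C)C#C | intermediate (not isolated)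
9 | (2R,3S)-3-ethynyl-2-[5-(2-methyl-1,3-dioxolan-2-yl)pent-1-en-2-yl]pent-4-enoic acid | C=C(CCCC1(C)OCCO1)[C@H](C(=O)O)[C@H](C=C)C#C | intermediate
10 | tert-butyl (2R,3S)-3-ethynyl-2-[5-(2-methyl-1,3-dioxolan-2-yl)pent-1-en-2-yl]pent-4-enoate | C=C(CCCC1(C)OCCO1)[C@H](C(=O)OC(C)(C)C)[C@H](C=C)C#C | intermediate
11 | ethyl (2Z)-3-iodoprop-2-enoate | CCOC(=O)/C=C\I | starting material
12 | (3Z)-4-iodo-2-methylbut-3-en-2-ol | CC(C)(O)/C=C\I | intermediate
13 | tert-butyl (2R,3S,6Z)-3-ethenyl-8-hydroxy-8-methyl-2-[5-(2-methyl-1,3-dioxolan-2-yl)pent-1-en-2-yl]non-6-en-4-ynoate | C=C(CCCC1(C)OCCO1)[C@H](C(=O)OC(C)(C)C)[C@H](C=C)C#C/C=C\C(C)(C)O | intermediate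
14 | tert-butyl (2R,3R)-3-[(Z)-(5,5-dimethylfuran-2(5H)-ylidene)methyl]-2-[5-(2-methyl-1,3-dioxolan-2-yl)pent-1-en-2-yl]pent-4-enoate | C=C(CCCC1(C)OCCO1)[C@H](C(=O)OC(C)(C)C)[C@H](C=C)/C=C1/C=CC(C)(C)O1 | intermediate (not isolated)
15 | tert-butyl (2R,3S)-3-[(E)-(5,5-dimethylfuran-2(5H)-ylidene)(1,3-dioxolan-2-yl)methyl]-2-[5-(2-methyl-1,3-dioxolan-2-yl)pent-1-en-2-yl]pent-4-enoate | C=C(CCCC1(C)OCCO1)[C@H](C(=O)OC(C)(C)C)[C@H](C=C)/C(C1OCCO1)=C1/C=CC(C)(C)O1 | intermediate (not isolated)
16 | tert-butyl (2R,3S)-3-[(1E)-1-(5,5-dimethylfuran-2(5H)-ylidene)-2-oxoethyl]-2-[5-(2-methyl-1,3-dioxolan-2-yl)pent-1-en-2-yl]pent-4-enoate | C=C(CCCC1(C)OCCO1)[C@H](C(=O)OC(C)(C)C)[C@H](C=C)/C(C=O)=C1/C=CC(C)(C)O1 | intermediate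
17 | tert-butyl (2R,3S)-3-[(1E)-1-(5,5-dimethylfuran-2(5H)-ylidene)-2-oxoethyl]-2-[5-(2-methyl-1,3-dioxolan-2-yl)pent-1-en-2-yl]-5-oxopentanoate | C=C(CCCC1(C)OCCO1)[C@H](C(=O)OC(C)(C)C)[C@H](CC=O)/C(C=O)=C1/C=CC(C)(C)O1 | intermediate
18 | (2R,3S)-3-[(1E)-1-(5,5-dimethylfuran-2(5H)-ylidene)-2-oxoethyl]-5-oxo-2-(6-oxohept-1-en-2-yl)pentanoic acid | C=C(CCCC(C)=O)[C@H](C(=O)O)[C@H](CC=O)/C(C=O)=C1/C=CC(C)(C)O1 | target

**Step count and risks**
Total step count: 9. Longest linear sequence: 8 (steps 1, 2, 3, 4, 6, 7, 8, 9).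

Most likely to fail, first: step 7, the proposed new method. The oxocarbenium formed on C-alkylation could be trapped by the nearby 1,1-disubstituted alkene, the tertiary allylic alcohol could ionise before it cyclises, and the formyl capture could be slow or give E/Z mixtures before the enal equilibrates. The fallback uses known chemistry, sets out from 13 and returns at 16. Compound 13 is treated with N-iodosuccinimide and NaHCO3 in MeCN at 0 °C; anti 5-exo-dig iodoetherification gives tert-butyl (2R,3S)-3-[(E)-(5,5-dimethylfuran-2(5H)-ylidene)iodomethyl]-2-[5-(2-methyl-1,3-dioxolan-2-yl)pent-1-en-2-yl]pent-4-enoate F1, with iodine trans to the ring oxygen. The vinyl iodide is then formylated with retention by Stille reductive carbonylation (Pd(PPh3)4, CO 1 atm, Bu3SnH added slowly, THF, 50 °C), which gives 16 with the geometry fixed kinetically.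

Second: step 3. The α-alkenyl ester may not give the E(O) boron ketene acetal cleanly (lower anti:syn ratio), the sense or level of induction may differ from the precedent, and the bromoborane is a Lewis acid that could attack the dioxolane.

Third: step 8. The aldehyde:methyl ketone ratio may be modest at this hindered vinyl group, and Pd(II) may move the terminal alkene into conjugation. The fallback sets out from 16 and returns at 17. Cross-metathesis of 16 with vinylboronic acid pinacol ester (Hoveyda–Grubbs II, CH2Cl2, 40 °C) gives tert-butyl (2R,3S,4E)-3-[(1E)-1-(5,5-dimethylfuran-2(5H)-ylidene)-2-oxoethyl]-2-[5-(2-methyl-1,3-dioxolan-2-yl)pent-1-en-2-yl]-5-(4,4,5,5-tetramethyl-1,3,2-dioxaborolan-2-yl)pent-4-enoate F2. Oxidation of the alkenyl boronate with NaBO3·4H2O in THF/H2O at rt gives the enol and hence aldehyde 17.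

**Further compounds**
F1 | step 7 | tert-butyl (2R,3S)-3-[(E)-(5,5-dimethylfuran-2(5H)-ylidene)iodomethyl]-2-[5-(2-methyl-1,3-dioxolan-2-yl)pent-1-en-2-yl]pent-4-enoate | C=C(CCCC1(C)OCCO1)[C@H](C(=O)OC(C)(C)C)[C@H](C=C)/C(I)=C1/C=CC(C)(C)O1
F2 | step 8 | tert-butyl (2R,3S,4E)-3-[(1E)-1-(5,5-dimethylfuran-2(5H)-ylidene)-2-oxoethyl]-2-[5-(2-methyl-1,3-dioxolan-2-yl)pent-1-en-2-yl]-5-(4,4,5,5-tetramethyl-1,3,2-dioxaborolan-2-yl)pent-4-enoate | C=C(CCCC1(C)OCCO1)[C@H](C(=O)OC(C)(C)C)[C@H](/C=C/B1OC(C)(C)C(C)(C)O1)/C(C=O)=C1/C=CC(C)(C)O1
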